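The constants I can use are those the earlier runs give, and the first is a ceiling: in the autumn run reagent is the limiting reagent, charged at 46.2% of the substrate, and first product stands at 46.1% after 12.0 h.

| setting | autumn | spring | ochre | red | violet |
|---|---|---|---|---|---|
| substrate | 0.26 M | 0.26 M | 0.26 M | 0.26 M | 0.26 M |
| reagent | 0.12 M | 0.52 M | 0.130 M | 0.390 M | 0.780 M |
| remark | run made earlier | run made earlier |  |  |  |
| time |  |  | 12 h | 12 h | 12 h |

| run | time / h | first product / % | bis adduct / % |
|---|---|---|---|
| autumn | 2.50 | 45.3 | 0.4 |
| autumn | 5.00 | 45.4 | 0 |
| autumn | 8.00 | 44.6 | 0.1 |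
| autumn | 10.0 | 45.7 | 0.3 |
| autumn | 12.0 | 46.1 | 0 |
| spring | 1.00 | 92.8 | 4.7 |
| spring | 3.00 | 90.1 | 10.1 |
| spring | 6.00 | 87.6 | 13.1 |
| spring | 8.00 | 86.0 | 14.4 |
| spring | 12.0 | 85.9 | 13.5 |

(scatter of a reading: 0.5 percentage points)

- the analysis behind the earlier runs scatters by 0.5 percentage points, standard deviation

1. final first product, as a percentage of the substrate charged, for each flask in turn (ochre, red, violet)

But the spring run, with reagent at twice the substrate, shows a second constant: bis adduct reads 14.4% at 8.00 h and 13.5% at 12.0 h, so I take their mean, 14.0%, as its level. The gap to that level is 9.3 percentage points at 1.00 h and 3.9 points at 3.00 h, so the approach half-life, the time in which bis adduct closes half its remaining gap, reads 1.58 h. If the new flasks approach as spring does, which is my assumption, 12 h holds 7.59 half-lives, so I expect the asked values to be level values.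

The forecast gives 49.7%, 92.5% and 75%, with “relaxation time about 3 h, so all flasks equilibrate by 12 h”; that time is its figure, not my half-life.

The flasks give 49.7%, 92.3% and 76.6%, within the margin of the forecast.

    reagent + first product ⇌ bis adduct + by-product (K = 0.230, k = 0.00375 L mol⁻¹ min⁻¹)
    substrate + reagent → first product + by-product (k = 0.205 L mol⁻¹ min⁻¹)
    reagent → decomposition product (k = 1.12 × 10⁻⁴ min⁻¹)

In the red flask the first step ran while substrate was there, with a half-life of 0.14 h for substrate by that step alone, the other concentrations as charged, and bis adduct stood at 7.14% at 6.00 h and 7.66% at 12.0 h, a ratio of 93.2% against 93.3% from the counted half-lives, while in the violet flask bis adduct stood at 22.8% and 23.4% at those times. Decomposition ran alongside, with a half-life of 100 h for reagent by that step alone in the red flask, where reagent stood at 25.8% of its charge at 12.0 h and 14.0% at 120 h, when first product stood at 95.5%.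

The runs were generated by integration for an exercise, and the scatter is random.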